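The butanolide is traced back to a Z-trisubstituted olefin between C4 and C5, the two oxygen-bearing carbons of the five-membered ring. Only five carbons (C3, C4, C5, C1', C2') separate the lactone carbonyl C2 from the side-chain carbinol oxygen. These atoms can therefore be tied into a temporary seven-membered lactone. Ring-closing metathesis, indifferent to the like polarity of C4 and C5, acts on the but-3-enoate of a methallyl-substituted tertiary carbinol. It forges C4=C5 in one operation, and the ring enforces the Z geometry. Saponification, reagent-controlled Shi epoxidation and anti opening at C5 by the carboxyl group then translate this geometry into the C4/C5 configuration. C2' comes from (S)-2-methylglycidol.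

Key step: step 5

Remark: locants follow the target butanolide in all intermediates (O1, C2 = carbonyl, C3, C4 = carbinol carbon, C5 = quaternary carbon, side chain C1' and C2'); the L-fructose-derived enantiomer of the Shi ketone is assumed to be a purchasable catalyst.

Step 1
Reactants: 1 (S)-2-methylglycidol; 2 1-bromopentadecane
Product: 4 (2R)-2-methyloctadecane-1,2-diol, via pentadecylmagnesium bromide 3 (not isolated)
Conditions: 2 (2.3 equiv), Mg, THF, reflux; then CuI (10 mol%), 1, THF, -30 to 0 °C; aq NH4Cl
Reagents that add atoms: none
Why: Copper-catalysed Grignard opening of the epoxide (SN2) occurs at the unsubstituted CH2, so no bond to the fully substituted stereocentre is broken, and the Payne rearrangement of this alkoxide is degenerate and cannot erode the configuration.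

Step 2
Reactants: 4 (2R)-2-methyloctadecane-1,2-diol
Product: 6 (2R)-2-hexadecyl-2-methyloxirane, via primary tosylate 5 (not isolated)
Conditions: NaH (2.5 equiv), N-tosylimidazole (1.05 equiv), THF, 0 °C to rt
Reagents that add atoms: none
Why: Selective sulfonylation of the primary alkoxide followed by intramolecular Williamson closure (3-exo-tet) by the tertiary alkoxide keeps the C2'–O bond, so the stereocentre is carried over unchanged.

Step 3
Reactants: 6 (2R)-2-hexadecyl-2-methyloxirane; 7 isopropenylmagnesium bromide
Product: 8 (4R)-2,4-dimethylicos-1-en-4-ol
Conditions: 7 (2 equiv), CuI (10 mol%), THF, -40 to 0 °C; aq NH4Cl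
Reagents that add atoms: none
Why: Copper-catalysed SN2 opening of the 2,2-disubstituted epoxide takes place at its CH2 terminus, installing C1', C5 and the C5 methyl group as a methallyl unit without touching the tertiary carbinol stereocentre.

Step 4
Reactants: 8 (4R)-2,4-dimethylicos-1-en-4-ol; 9 but-3-enoyl chloride
Product: 11 (4R)-2,4-dimethylicos-1-en-4-yl but-3-enoate, via lithium alkoxide 10 (not isolated)
Conditions: n-BuLi (1.05 equiv), THF, -78 °C; then 9 (1.3 equiv), -78 to 0 °C
Reagents that add atoms: none
Why: O-Acylation of the preformed lithium tert-alkoxide overcomes the low nucleophilicity of the tertiary carbinol, and if part of 9 is first dehydrochlorinated to vinylketene, alkoxide addition and kinetic alpha-protonation of the dienolate lead to the same beta,gamma-unsaturated ester, with the C–O bond at the stereocentre untouched.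

Step 5
Reactants: 11 (4R)-2,4-dimethylicos-1-en-4-yl but-3-enoate
Product: 12 (7R)-7-hexadecyl-5,7-dimethyl-6,7-dihydrooxepin-2(3H)-one
Conditions: Hoveyda–Grubbs II (5 mol%), 1,4-benzoquinone (10 mol%), toluene (2 mM), 80 °C, argon sparge
Reagents that add atoms: none
Why: Ring-closing olefin metathesis: the catalyst loads onto the monosubstituted vinyl group of the butenoate to give the C4 ruthenium alkylidene, which adds to the 1,1-disubstituted C5=CH2 unit through a metallacyclobutane and expels ethene, so the new C4=C5 bond itself closes the ring. The closest known reaction type is RCM of alkenoates of homoallylic alcohols to unsaturated seven-membered lactones bearing a trisubstituted olefin, including temporary-tether RCM used to fix olefin geometry. The only ring closed is the seven-membered oxepinone (O, C2, C3, C4, C5, C1', C2'), formed by intramolecular [2+2] cycloaddition and cycloreversion with both olefin carbons ending endocyclic. No stereocentre is created, but a seven-membered ring can hold only a cis ring olefin, so the trisubstituted alkene should form solely as the Z isomer (C3 cis to C1'), a geometry that open-chain olefination of the corresponding methyl ketone would not control and on which the C4/C5 relative configuration rests in step 7. The step needs cyclisation over oligomerisation and no drift of the beta,gamma-olefin into conjugation. The fully substituted C2' (gem-dialkyl effect) favours the folded ester rotamer, the hindered 1,1-disubstituted olefin does not homodimerise, high dilution suppresses cross metathesis, and benzoquinone intercepts ruthenium hydrides.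

Step 6
Reactants: 12 (7R)-7-hexadecyl-5,7-dimethyl-6,7-dihydrooxepin-2(3H)-one
Product: 13 (3Z,6R)-6-hydroxy-4,6-dimethyldocos-3-enoic acid
Conditions: LiOH (3 equiv), THF/MeOH/H2O, 0 °C to rt; then 1 M HCl to pH 4
Reagents that add atoms: lithium hydroxide, [Li+].[OH-]
Why: Saponification (acyl–oxygen cleavage) of the strained seven-membered lactone leaves the tertiary C2'–O bond, its configuration and the Z olefin intact, and the resulting carboxylate is no longer prone to alpha-deprotonation or double-bond migration.

Step 7
Reactants: 13 (3Z,6R)-6-hydroxy-4,6-dimethyldocos-3-enoic acid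
Product: 15 (4S,5S)-4-hydroxy-5-[(2R)-2-hydroxy-2-methyloctadecyl]-5-methyloxolan-2-one, via epoxy acid 14 (not isolated)
Conditions: ent-Shi ketone (30 mol%), Oxone, K2CO3, Bu4NHSO4, MeCN/DMM, aq Na2B4O7–EDTA buffer (pH 10.5), 0 °C; then 1 M HCl to pH 3, EtOAc, rt
Reagents that add atoms: Oxone (active component potassium peroxymonosulfate), [K+].[O-]S(=O)(=O)OO
Why: Shi asymmetric epoxidation (chiral dioxirane, spiro transition state) delivers oxygen under reagent control to the olefin face that makes C4 S (the D-fructose catalyst gives R at the CH carbon of trialkyl olefins, hence its enantiomer), and on acidification the epoxy acid lactonises by stereospecific anti opening at the tertiary, cation-stabilising C5 with inversion, so that Z geometry plus anti addition places the 4-OH cis to the side chain and sets C5 as S.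

Compound list
1 | (S)-2-methylglycidol, [(2S)-2-methyloxiran-2-yl]methanol | C[C@@]1(CO1)CO | starting material
2 | 1-bromopentadecane | CCCCCCCCCCCCCCCBr | starting material
3 | pentadecylmagnesium bromide | CCCCCCCCCCCCCCC[Mg]Br | intermediate
4 | (2R)-2-methyloctadecane-1,2-diol | CCCCCCCCCCCCCCCC[C@@](C)(O)CO | intermediate
5 | (2R)-2-hydroxy-2-methyloctadecyl 4-methylbenzenesulfonate | CCCCCCCCCCCCCCCC[C@@](C)(O)COS(=O)(=O)c1ccc(C)cc1 | intermediate
6 | (2R)-2-hexadecyl-2-methyloxirane | CCCCCCCCCCCCCCCC[C@]1(C)CO1 | intermediate
7 | isopropenylmagnesium bromide (prop-1-en-2-ylmagnesium bromide) | CC(=C)[Mg]Br | starting material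
8 | (4R)-2,4-dimethylicos-1-en-4-ol | CCCCCCCCCCCCCCCC[C@@](C)(O)CC(C)=C | intermediate
9 | but-3-enoyl chloride | C=CCC(=O)Cl | starting material
10 | lithium (4R)-2,4-dimethylicos-1-en-4-olate | CCCCCCCCCCCCCCCC[C@@](C)([O-])CC(C)=C.[Li+] | intermediate
11 | (4R)-2,4-dimethylicos-1-en-4-yl but-3-enoate | CCCCCCCCCCCCCCCC[C@@](C)(OC(=O)CC=C)CC(C)=C | intermediate
12 | (7R)-7-hexadecyl-5,7-dimethyl-6,7-dihydrooxepin-2(3H)-one | CCCCCCCCCCCCCCCC[C@]1(C)CC(C)=CCC(=O)O1 | intermediate
13 | (3Z,6R)-6-hydroxy-4,6-dimethyldocos-3-enoic acid | CCCCCCCCCCCCCCCC[C@@](C)(O)C/C(C)=C\CC(=O)O | intermediate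
14 | 2-[(2S,3R)-3-[(2R)-2-hydroxy-2-methyloctadecyl]-3-methyloxiran-2-yl]acetic acid | CCCCCCCCCCCCCCCC[C@@](C)(O)C[C@@]1(C)O[C@H]1CC(=O)O | intermediate
15 | (4S,5S)-4-hydroxy-5-[(2R)-2-hydroxy-2-methyloctadecyl]-5-methyloxolan-2-one | CCCCCCCCCCCCCCCC[C@@](C)(O)C[C@]1(C)OC(=O)C[C@@H]1O | target

Total step count: 7. Longest linear sequence: 7 steps (from 1).

Steps most likely to fail

1. Step 5.
- What may go wrong: the ruthenium alkylidene may engage a second molecule faster than the hindered 1,1-disubstituted olefin (oligomerisation). Ruthenium hydrides may also move the double bond into conjugation before closure.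
- Fallback: setting out from 11, exhaustive ozonolysis (O3, CH2Cl2, -78 °C; Me2S) would give the keto aldehyde (4R)-4-methyl-2-oxoicosan-4-yl 3-oxopropanoate F1. An intramolecular McMurry coupling (TiCl3(DME)1.5, Zn–Cu, DME, reflux, slow addition) would then join the same two carbons reductively as carbonyl carbons. This closes the same ring and comes back to the route at 12.

2. Step 7.
- What may go wrong: the dioxirane may discriminate poorly between the olefin faces, because the substituent cis to C3 is a bulky neopentyl-type group. Partial ionisation at C5 during the opening may also blur the inversion.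
- Fallback: setting out from 13, esterification (TMSCHN2, toluene/MeOH) would give methyl (3Z,6R)-6-hydroxy-4,6-dimethyldocos-3-enoate F2. A hydroxyl-directed, ligand-controlled epoxidation of this tertiary homoallylic alcohol (Hf(OtBu)4, chiral bishydroxamic acid, cumene hydroperoxide) would give methyl 2-[(2S,3R)-3-[(2R)-2-hydroxy-2-methyloctadecyl]-3-methyloxiran-2-yl]acetate F3. Catalytic CSA in wet CH2Cl2 would then trigger the same anti lactonisation with loss of the ester methyl group, coming back to the route at 15.

3. Step 4.
- What may go wrong: acylation of the hindered alkoxide may stall while the acid chloride is consumed by ketene oligomerisation. Base may also shift the double bond to the crotonate.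
- Fallback: setting out from 8, acylation with the more reactive and non-isomerisable chloroacetyl chloride (pyridine, cat. DMAP, CH2Cl2) would give (4R)-2,4-dimethylicos-1-en-4-yl chloroacetate F4. A palladium-catalysed Suzuki–Miyaura alkenylation of the alpha-chloro ester with potassium vinyltrifluoroborate (XPhos–Pd precatalyst, K2CO3, THF/H2O) would build the vinyl group afterwards, coming back to the route at 11.

Further compounds
F1 | step 5 | (4R)-4-methyl-2-oxoicosan-4-yl 3-oxopropanoate | CCCCCCCCCCCCCCCC[C@@](C)(OC(=O)CC=O)CC(C)=O
F2 | step 7 | methyl (3Z,6R)-6-hydroxy-4,6-dimethyldocos-3-enoate | CCCCCCCCCCCCCCCC[C@@](C)(O)C/C(C)=C\CC(=O)OC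
F3 | step 7 | methyl 2-[(2S,3R)-3-[(2R)-2-hydroxy-2-methyloctadecyl]-3-methyloxiran-2-yl]acetate | CCCCCCCCCCCCCCCC[C@@](C)(O)C[C@@]1(C)O[C@H]1CC(=O)OC
F4 | step 4 | (4R)-2,4-dimethylicos-1-en-4-yl chloroacetate | CCCCCCCCCCCCCCCC[C@@](C)(OC(=O)CCl)CC(C)=C
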